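**Retrosynthetic overview**
1. Styryl C–C bond last: Heck reaction of vinylcyclohexene 14 with 8-iodo-7-methoxycoumarin 17. The quaternary carbon has no hydrogen, so only the E-alkene can form.
2. Cyclohexene C2=C3 by ring-closing metathesis of acyclic triene 13. The carbocycle is the last ring made; coumarin ring A is made in step 1 and coumarin ring B is bought as umbelliferone.
3. Key step: the C1–C6 bond and both stereocentres are set at once by a Pd-catalysed enantio- and diastereoselective allyl–allyl cross-coupling of cinnamyl chloride 7 with E-allylboronate 12. This replaces the biomimetic diene + diene Diels–Alder.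
4. 7 comes from 5-bromo-2-hydroxy-4-methoxybenzaldehyde 1; 12 from 5-methylhex-5-en-2-one 8; 17 from umbelliferone 15.

Assumption: the SMILES is read as the (1R,6R) isomer with the 6-coumarinyl and styryl groups cis; the sense of induction of the (R)-ligand in step 7 is assigned by analogy with simple cinnamyl electrophiles, and the mirror-image ligand would be taken if the first run showed the opposite sense.

**Step 1**
Reactants: 1 5-bromo-2-hydroxy-4-methoxybenzaldehyde
Product: 3 6-bromo-7-methoxy-2H-chromen-2-one, via hydroxycinnamate ester 2 (not isolated)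
Conditions: Ph3P=CHCO2Et (1.2 equiv), N,N-diethylaniline, reflux (about 215 °C), 4 h
Reagents that add atoms: ethyl (triphenylphosphoranylidene)acetate, CCOC(=O)C=P(c1ccccc1)(c1ccccc1)c1ccccc1
Why: Wittig olefination of the salicylaldehyde, followed at reflux by E-to-Z isomerisation and lactonisation, gives the coumarin directly; no stereocentre is formed.

**Step 2**
Reactants: 3 6-bromo-7-methoxy-2H-chromen-2-one; 4 (2E)-3-(tributylstannyl)prop-2-en-1-ol
Product: 5 6-[(1E)-3-hydroxyprop-1-en-1-yl]-7-methoxy-2H-chromen-2-one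
Conditions: Pd(PPh3)4 (5 mol %), CuI (10 mol %), CsF (2 equiv), DMF, 80 °C
Reagents that add atoms: none
Why: Migita–Kosugi–Stille coupling transfers the alkenyl group with retention of E geometry (CuI and CsF speed up transmetalation) and tolerates the free hydroxyl and the lactone.

**Step 3**
Reactants: 5 6-[(1E)-3-hydroxyprop-1-en-1-yl]-7-methoxy-2H-chromen-2-one
Product: 7 6-[(1E)-3-chloroprop-1-en-1-yl]-7-methoxy-2H-chromen-2-one, via allylic mesylate 6 (not isolated)
Conditions: MsCl (1.2 equiv), LiCl (3 equiv), 2,4,6-collidine (1.5 equiv), DMF, 0 °C to rt; used promptly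
Reagents that add atoms: lithium chloride, [Li+].[Cl-] (chlorine of 7); methanesulfonyl chloride, CS(=O)(=O)Cl (mesyl group of 6 only)
Why: Collington–Meyers allylic chlorination (mesylation, then SN2 displacement by chloride) gives the primary E-chloride without acid; no stereocentre is formed.

**Step 4**
Reactants: 8 5-methylhex-5-en-2-one
Product: 9 ethyl (2E)-3,6-dimethylhepta-2,6-dienoate
Conditions: (EtO)2P(O)CH2CO2Et (1.3 equiv), NaH (1.3 equiv), THF, 0 °C to rt; E isomer (about 4:1 E:Z expected) separated by chromatography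
Reagents that add atoms: triethyl phosphonoacetate, CCOC(=O)CP(=O)(OCC)OCC
Why: Horner–Wadsworth–Emmons olefination of the methyl ketone gives mainly the E-enoate (chain trans to the ester), and removing the Z isomer here supplies geometrically pure material for the key step.

**Step 5**
Reactants: 9 ethyl (2E)-3,6-dimethylhepta-2,6-dienoate
Product: 11 (2E)-3,6-dimethylhepta-2,6-dien-1-ol, via dienal 10 (not isolated)
Conditions: i-Bu2AlH (2.5 equiv), CH2Cl2, −78 to 0 °C; aq. KNaC4H4O6 work-up
Reagents that add atoms: none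
Why: i-Bu2AlH reduces the conjugated ester 1,2- through the aldehyde to the allylic alcohol without touching either alkene or its geometry.

**Step 6**
Reactants: 11 (2E)-3,6-dimethylhepta-2,6-dien-1-ol
Product: 12 2-[(2E)-3,6-dimethylhepta-2,6-dien-1-yl]-4,4,5,5-tetramethyl-1,3,2-dioxaborolane
Conditions: B2pin2 (1.2 equiv), Pd(MeCN)4(BF4)2 (5 mol %), DMSO/MeOH 1:1, 50 °C
Reagents that add atoms: bis(pinacolato)diboron, CC1(C)OB(OC1(C)C)B1OC(C)(C)C(C)(C)O1
Why: Pd-catalysed allylic borylation through a π-allylpalladium puts boron on the unsubstituted terminus, and the E geometry is kept because syn/anti exchange would need palladium σ-bound at the tertiary carbon.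

**Step 7**
Reactants: 7 6-[(1E)-3-chloroprop-1-en-1-yl]-7-methoxy-2H-chromen-2-one; 12 2-[(2E)-3,6-dimethylhepta-2,6-dien-1-yl]-4,4,5,5-tetramethyl-1,3,2-dioxaborolane
Product: 13 6-[(3R,4R)-4-ethenyl-4,7-dimethylocta-1,7-dien-3-yl]-7-methoxy-2H-chromen-2-one
Conditions: Pd2(dba)3 (2.5 mol %), (R)-2,2'-bis(di-2-furylphosphino)-6,6'-dimethoxy-1,1'-biphenyl [(R)-MeO-furyl-BIPHEP] (6 mol %), CsF (3 equiv), degassed THF, 60 °C (not hotter, to avoid Cope rearrangement of the 1,5-diene)
Reagents that add atoms: none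
Why: Proposed new method: zerovalent palladium ionises 7 to a π-allyl complex, CsF-assisted transmetalation of 12 gives a bis(η1-allyl)palladium, and the small-bite-angle diphosphine enforces 3,3'-reductive elimination through a chair-like transition state with the E-aryl group and the E-homoallyl chain both pseudo-equatorial, which gives the like (3R,4R) pair (aryl and vinyl cis after ring closure) while the ligand selects the benzylic face; the closest known reaction type is the Pd/chiral-diphosphine enantio- and diastereoselective allyl–allyl cross-coupling of prochiral allylboronates with cinnamyl chlorides, here extended to a γ,γ-dialkyl allylboronate so that a quaternary centre forms next to the benzylic one.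

**Step 8**
Reactants: 13 6-[(3R,4R)-4-ethenyl-4,7-dimethylocta-1,7-dien-3-yl]-7-methoxy-2H-chromen-2-one
Product: 14 6-[(1R,6R)-6-ethenyl-3,6-dimethylcyclohex-2-en-1-yl]-7-methoxy-2H-chromen-2-one
Conditions: second-generation Hoveyda–Grubbs catalyst RuCl2(=CH-C6H4-2-O-i-Pr)(H2IMes) (5 mol %), CH2Cl2 (5 mM), 40 °C
Reagents that add atoms: none
Why: In this ring-closing metathesis the ruthenium carbene forms fastest at the vinyl group on the tertiary benzylic carbon and closes onto the 1,1-disubstituted alkene to give the trisubstituted cyclohexene, while the vinyl group on the quaternary carbon initiates slowly and is kept for step 11; the stereocentres are not involved.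

**Step 9**
Reactants: 15 7-hydroxy-2H-chromen-2-one
Product: 16 7-hydroxy-8-iodo-2H-chromen-2-one
Conditions: I2 (1.05 equiv), KI, 20% aq. NH3, 0 °C to rt; then dilute HCl
Reagents that add atoms: iodine, II
Why: Electrophilic aromatic iodination of the phenoxide goes to C8, the position ortho to the phenoxide oxygen and flanked by the ring oxygen.

**Step 10**
Reactants: 16 7-hydroxy-8-iodo-2H-chromen-2-one
Product: 17 8-iodo-7-methoxy-2H-chromen-2-one
Conditions: MeI (2 equiv), K2CO3 (2 equiv), acetone, reflux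
Reagents that add atoms: iodomethane, CI
Why: Williamson O-methylation of the phenol; the lactone is stable to K2CO3 in acetone.

**Step 11**
Reactants: 14 6-[(1R,6R)-6-ethenyl-3,6-dimethylcyclohex-2-en-1-yl]-7-methoxy-2H-chromen-2-one; 17 8-iodo-7-methoxy-2H-chromen-2-one
Product: 18 6-[(1R,6R)-6-[(E)-2-(7-methoxy-2-oxo-2H-chromen-8-yl)ethenyl]-3,6-dimethylcyclohex-2-en-1-yl]-7-methoxy-2H-chromen-2-one
Conditions: Pd(OAc)2 (10 mol %), n-Bu4NCl (1 equiv), NaHCO3 (2.5 equiv), DMF, 85 °C
Reagents that add atoms: none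
Why: In this Mizoroki–Heck reaction (Jeffery conditions) the aryl group adds to the terminal carbon of the vinyl group and, as the quaternary carbon has no hydrogen, β-hydride elimination can only give the E-styrene; the ring alkene and the coumarin double bonds are far less reactive and both stereocentres are untouched.

**Compound list**
1 | 5-bromo-2-hydroxy-4-methoxybenzaldehyde | COc1cc(O)c(C=O)cc1Br | starting material
2 | ethyl (2E)-3-(5-bromo-2-hydroxy-4-methoxyphenyl)prop-2-enoate | CCOC(=O)/C=C/c1cc(Br)c(OC)cc1O | intermediate (not isolated)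
3 | 6-bromo-7-methoxy-2H-chromen-2-one | COc1cc2oc(=O)ccc2cc1Br | intermediate
4 | (2E)-3-(tributylstannyl)prop-2-en-1-ol | CCCC[Sn](CCCC)(CCCC)/C=C/CO | starting material
5 | 6-[(1E)-3-hydroxyprop-1-en-1-yl]-7-methoxy-2H-chromen-2-one | COc1cc2oc(=O)ccc2cc1/C=C/CO | intermediate
6 | (2E)-3-(7-methoxy-2-oxo-2H-chromen-6-yl)prop-2-en-1-yl methanesulfonate | COc1cc2oc(=O)ccc2cc1/C=C/COS(C)(=O)=O | intermediate (not isolated)
7 | 6-[(1E)-3-chloroprop-1-en-1-yl]-7-methoxy-2H-chromen-2-one | COc1cc2oc(=O)ccc2cc1/C=C/CCl | intermediate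
8 | 5-methylhex-5-en-2-one | CC(=O)CCC(C)=C | starting material
9 | ethyl (2E)-3,6-dimethylhepta-2,6-dienoate | CCOC(=O)/C=C(\C)CCC(C)=C | intermediate
10 | (2E)-3,6-dimethylhepta-2,6-dienal | O=C/C=C(\C)CCC(C)=C | intermediate (not isolated)
11 | (2E)-3,6-dimethylhepta-2,6-dien-1-ol | OC/C=C(\C)CCC(C)=C | intermediate
12 | 2-[(2E)-3,6-dimethylhepta-2,6-dien-1-yl]-4,4,5,5-tetramethyl-1,3,2-dioxaborolane | CC(=C)CC/C(C)=C/CB1OC(C)(C)C(C)(C)O1 | intermediate
13 | 6-[(3R,4R)-4-ethenyl-4,7-dimethylocta-1,7-dien-3-yl]-7-methoxy-2H-chromen-2-one | COc1cc2oc(=O)ccc2cc1[C@H](C=C)[C@@](C)(C=C)CCC(C)=C | intermediate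
14 | 6-[(1R,6R)-6-ethenyl-3,6-dimethylcyclohex-2-en-1-yl]-7-methoxy-2H-chromen-2-one | COc1cc2oc(=O)ccc2cc1[C@@H]1C=C(C)CC[C@]1(C)C=C | intermediate
15 | 7-hydroxy-2H-chromen-2-one (umbelliferone) | O=c1ccc2ccc(O)cc2o1 | starting material
16 | 7-hydroxy-8-iodo-2H-chromen-2-one | O=c1ccc2ccc(O)c(I)c2o1 | intermediate
17 | 8-iodo-7-methoxy-2H-chromen-2-one | COc1ccc2ccc(=O)oc2c1I | intermediate
18 | 6-[(1R,6R)-6-[(E)-2-(7-methoxy-2-oxo-2H-chromen-8-yl)ethenyl]-3,6-dimethylcyclohex-2-en-1-yl]-7-methoxy-2H-chromen-2-one (CNP0287121.3) | COc1cc2oc(=O)ccc2cc1[C@@H]1C=C(C)CC[C@]1(C)/C=C/c1c(OC)ccc2ccc(=O)oc12 | target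

**Totals**
Total step count: 11. Longest linear sequence: 6 steps (1, 2, 3, 7, 8, 11 or 4, 5, 6, 7, 8, 11).

**Three steps most likely to fail**

Step 7 (congested allyl–allyl coupling). The risks are coupling at the unsubstituted carbon of the boronate instead of the branched/branched mode, and weak diastereocontrol at the quaternary carbon. The fallback exchanges the roles of the two allyl partners; it sets out from 5 and 8 and comes back at 13. Alcohol 5 is borylated as in step 6 (B2pin2, Pd(MeCN)4(BF4)2, DMSO/MeOH) to 7-methoxy-6-[(1E)-3-(4,4,5,5-tetramethyl-1,3,2-dioxaborolan-2-yl)prop-1-en-1-yl]-2H-chromen-2-one F1. Ketone 8 and vinylmagnesium bromide (CH2=CHMgBr, THF, 0 °C) give racemic 3,6-dimethylhepta-1,6-dien-3-ol F2, which n-BuLi and Boc2O convert into tert-butyl 3,6-dimethylhepta-1,6-dien-3-yl carbonate F3. Pd2(dba)3 with the chiral diphosphine then joins F1 and F3. The quaternary carbon now comes from a π-allylpalladium electrophile formed by stereoconvergent ionisation, and the benzylic carbon from the γ-aryl allylboronate, giving 13.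

Step 8 (ring-closing metathesis). The risk is a competing five-membered ring closure between the quaternary vinyl group and the 1,1-disubstituted alkene. The fallback builds the cyclohexene without metathesis; it sets out from 3 and comes back at 14. Heck reaction of 3 with 2-methylbut-3-en-2-ol (Pd(OAc)2, n-Bu4NCl, NaHCO3, DMF, 90 °C) gives 6-[(1E)-3-hydroxy-3-methylbut-1-en-1-yl]-7-methoxy-2H-chromen-2-one F4. Dehydration (cat. p-TsOH, toluene, 60 °C) gives 7-methoxy-6-[(1E)-3-methylbuta-1,3-dien-1-yl]-2H-chromen-2-one F5. An enantioselective [4+2] cycloaddition of F5 with methacrolein, catalysed by a triflimide-activated chiral B-aryl oxazaborolidine (CH2Cl2, −78 °C, formyl group endo), gives (1S,2S)-2-(7-methoxy-2-oxo-2H-chromen-6-yl)-1,4-dimethylcyclohex-3-ene-1-carbaldehyde F6. Methylenation (Ph3P=CH2, THF, −78 to 0 °C) then gives 14.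

Step 11 (Heck reaction of a di-ortho-substituted aryl iodide with a neopentyl-type alkene). The risk is slow insertion of the hindered alkene into the hindered arylpalladium. The fallback puts boron on the alkene first and then uses a Suzuki coupling; it sets out from 14 and comes back at 18. A Pd-catalysed boryl-Heck reaction of 14 with B-chlorocatecholborane and a trialkylamine gives 6-[(1R,6R)-6-[(E)-2-(1,3,2-benzodioxaborol-2-yl)ethenyl]-3,6-dimethylcyclohex-2-en-1-yl]-7-methoxy-2H-chromen-2-one F7. Exchange with pinacol in the same flask gives 6-[(1R,6R)-3,6-dimethyl-6-[(E)-2-(4,4,5,5-tetramethyl-1,3,2-dioxaborolan-2-yl)ethenyl]cyclohex-2-en-1-yl]-7-methoxy-2H-chromen-2-one F8. Suzuki–Miyaura coupling of F8 with 17 (Pd(OAc)2, SPhos, K3PO4, THF/H2O, 50 °C) gives 18 with retention of the E geometry.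

**Further compounds**
F1 | step 7 | 7-methoxy-6-[(1E)-3-(4,4,5,5-tetramethyl-1,3,2-dioxaborolan-2-yl)prop-1-en-1-yl]-2H-chromen-2-one | COc1cc2oc(=O)ccc2cc1/C=C/CB1OC(C)(C)C(C)(C)O1
F2 | step 7 | 3,6-dimethylhepta-1,6-dien-3-ol (racemic) | C=CC(C)(O)CCC(C)=C
F3 | step 7 | tert-butyl 3,6-dimethylhepta-1,6-dien-3-yl carbonate (racemic) | C=CC(C)(OC(=O)OC(C)(C)C)CCC(C)=C
F4 | step 8 | 6-[(1E)-3-hydroxy-3-methylbut-1-en-1-yl]-7-methoxy-2H-chromen-2-one | COc1cc2oc(=O)ccc2cc1/C=C/C(C)(C)O
F5 | step 8 | 7-methoxy-6-[(1E)-3-methylbuta-1,3-dien-1-yl]-2H-chromen-2-one | COc1cc2oc(=O)ccc2cc1/C=C/C(C)=C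
F6 | step 8 | (1S,2S)-2-(7-methoxy-2-oxo-2H-chromen-6-yl)-1,4-dimethylcyclohex-3-ene-1-carbaldehyde | COc1cc2oc(=O)ccc2cc1[C@@H]1C=C(C)CC[C@]1(C)C=O
F7 | step 11 | 6-[(1R,6R)-6-[(E)-2-(1,3,2-benzodioxaborol-2-yl)ethenyl]-3,6-dimethylcyclohex-2-en-1-yl]-7-methoxy-2H-chromen-2-one | COc1cc2oc(=O)ccc2cc1[C@@H]1C=C(C)CC[C@]1(C)/C=C/B1Oc2ccccc2O1
F8 | step 11 | 6-[(1R,6R)-3,6-dimethyl-6-[(E)-2-(4,4,5,5-tetramethyl-1,3,2-dioxaborolan-2-yl)ethenyl]cyclohex-2-en-1-yl]-7-methoxy-2H-chromen-2-one | COc1cc2oc(=O)ccc2cc1[C@@H]1C=C(C)CC[C@]1(C)/C=C/B1OC(C)(C)C(C)(C)O1
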